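## Retrosynthetic overview

1. Target ⇐ phenol release ⇐ α-face epoxidation of C8=C9 ⇐ 4-OH-directed hydrogenation of C6=C7 in dienol aroate 17. O6 is the carbonyl oxygen of enone 13, acylated as its extended dienolate, so C6 is never a free carbinol.
2. Key disconnection: C1–C2 and C4–C5 are made in one operation. This is a desymmetrising [3+2] annulation of the β-zincio ketone from 1-isopropylcyclopropanol (C2–C4, C11–C13, O4) onto the achiral dienone 7.
3. Feature used: in the seven-membered ring, C1(CH3) and C8(CH3) lie symmetrically about C6–O, with C5/C7 and C10/C9 as pairs. 3,6-Dimethylcyclohepta-2,6-dienone 7 therefore already holds C1, C5–C10, C14, C15 and O6.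
4. 7 ⇐ loss of an oxygen bridge as water ⇐ (4+3) cycloaddition of 2,5-dimethylfuran with an oxyallyl cation.
5. Ring order: seven-membered ring (step 1), five-membered ring (step 5), oxirane (step 8).

Key step: step 5

**Remark on the chemistry.** Daucane numbering is used: C1 is the quaternary fusion carbon (CH3-15), C4 the carbinol carbon bearing isopropyl, C5 the fusion CH, C6 the acyloxy carbon and C8 bears CH3-14. α is the face of H-5 and β the face of CH3-15. The enantiomer of the chiral ligand in step 5 is taken to be the one that delivers carbon to the α face of C1.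

## Route

**Step 1**
Reactants: 1 2,5-dimethylfuran; 2 1,1,3,3-tetrabromopropan-2-one
Product: 4 1,5-dimethyl-8-oxabicyclo[3.2.1]oct-6-en-3-one (meso), via dibromo cycloadduct 3 (not isolated)
Conditions: Zn–Cu, THF, −10 °C→rt; then Zn–Cu, NH4Cl-sat. MeOH, rt
Reagents that add atoms: none
Why: Zinc generates the dibromo-oxyallyl cation from 2, which adds to the furan diene in a (4+3) cycloaddition, and zinc then removes both α-bromides of 3; the bicycle is meso, so no stereochemical issue arises.

**Step 2**
Reactants: 4 1,5-dimethyl-8-oxabicyclo[3.2.1]oct-6-en-3-one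
Product: 5 1,5-dimethyl-8-oxabicyclo[3.2.1]octan-3-one (meso)
Conditions: H2 (1 atm), Pd/C, EtOAc, rt
Reagents that add atoms: none
Why: Heterogeneous hydrogenation saturates the strained disubstituted alkene and leaves the ketone, which removes the unsaturation that would lead to a tropone in step 3.

**Step 3**
Reactants: 5 1,5-dimethyl-8-oxabicyclo[3.2.1]octan-3-one
Product: 7 3,6-dimethylcyclohepta-2,6-dien-1-one, via hydroxy enone 6 (not isolated)
Conditions: TsOH·H2O (10 mol %), toluene, reflux, Dean–Stark
Reagents that add atoms: none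
Why: Both C–O bonds of the bridge are tertiary and β to the ketone, so acid-catalysed β-elimination (retro-oxa-Michael) followed by dehydration of 6 should give the doubly conjugated dienone under equilibrating conditions.

**Step 4**
Reactants: 8 methyl 2-methylpropanoate
Product: 9 1-(propan-2-yl)cyclopropan-1-ol
Conditions: EtMgBr (2.2 equiv), Ti(OiPr)4 (10 mol %), Et2O, 0 °C→rt; 10% aq H2SO4
Reagents that add atoms: ethylmagnesium bromide, CC[Mg]Br
Why: In the Kulinkovich reaction, the titanacyclopropane formed from EtMgBr acts as a 1,2-dicarbanion towards the ester and gives the 1-substituted cyclopropanol.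

**Step 5**
Reactants: 7 3,6-dimethylcyclohepta-2,6-dien-1-one; 9 1-(propan-2-yl)cyclopropan-1-ol
Product: 13 4β-(trimethylsilyloxy)dauc-7-en-6-one (trans-fused, 5α-H, CH3-15 β), via β-zincio ketone 10 (not isolated), via zinc dienolate 11 (not isolated), via zinc aldolate 12 (not isolated)
Conditions: 9, Et2Zn (1.1 equiv), THF, 0 °C→rt; Cu(OTf)2 (5 mol %), chiral bidentate NHC ligand (5 mol %), 7 (1.2 equiv), −30 °C→rt; TMSCl, Et3N, 0 °C
Reagents that add atoms: chlorotrimethylsilane, C[Si](C)(C)Cl
Why: Proposed new method: Et2Zn turns 9 into its zinc cyclopropoxide, which opens at one of its two equivalent C1–CH2 bonds to the β-zincio ketone 10; transmetallation to the chiral NHC–Cu catalyst and 1,4-addition to one of the two homotopic β-methyl enone units of 7 makes C1–C2 and the zinc dienolate 11, whose C5 then attacks the pendant isopropyl ketone (5-(enolexo)-exo-trig aldol) to make C4–C5 and close the five-membered ring as the chelated aldolate 12. The closest known reaction types are Cu-catalysed enantioselective conjugate addition of dialkylzincs to β-substituted cyclic enones (all-carbon quaternary centres), Cu-mediated C–C coupling of zinc homoenolates made from cyclopropanols with Et2Zn, tandem conjugate addition–aldol cyclisation, and metal-catalysed [3+2] annulation of cyclopropanols with alkynes; their union on an enone is new. C1 is set by the catalyst, which chooses the enone face. C5 and C4 are set under equilibrium (enolisation at C5, retro-aldol/aldol at C4–C5): the O4–Zn–O6 chelate needs O4 cis to C6 on the cyclopentane, and of the two chelated isomers the trans-fused one (4β-O, 5α-H) keeps the isopropyl group anti to CH3-15. Mono-addition is needed and should be secured by the excess of 7 and by the second enone staying masked in the cross-conjugated dienolate until the aldol step; TMSCl then caps O4 so that no retro-aldol can follow.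

**Step 6**
Reactants: 13 4β-(trimethylsilyloxy)dauc-7-en-6-one; 14 4-(acetyloxy)benzoyl chloride
Product: 17 6-[4-(acetyloxy)benzoyloxy]dauca-6,8-dien-4β-ol, via potassium dienolate 15 (not isolated), via silylated dienol aroate 16 (not isolated)
Conditions: KHMDS (1.1 equiv), THF, −78 °C; 14, −78→−40 °C; then citric acid, MeOH, 0 °C
Reagents that add atoms: none
Why: This is γ-enolisation followed by enol ester formation: C5–H is tertiary and shielded, so the base should take the ring γ-proton at C9 (cis to the carbonyl), the hard acyl chloride should trap the potassium dienolate on oxygen, and mild acid should then remove only the tertiary TMS ether.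

**Step 7**
Reactants: 17 6-[4-(acetyloxy)benzoyloxy]dauca-6,8-dien-4β-ol
Product: 18 6α-[4-(acetyloxy)benzoyloxy]dauc-8-en-4β-ol
Conditions: [Rh(nbd)(dppb)]BF4 (5 mol %), H2 (1 atm, stopped after 1 equiv), CH2Cl2, 0 °C
Reagents that add atoms: none
Why: In this hydroxy-directed homogeneous hydrogenation, the cationic rhodium is held by the 4β-OH and the ester carbonyl at C6=C7 and should add H2 from the β face, which sets 6β-H (6α-ester) and leaves the undirected C8=C9.

**Step 8**
Reactants: 18 6α-[4-(acetyloxy)benzoyloxy]dauc-8-en-4β-ol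
Product: 19 8α,9α-epoxy-6α-[4-(acetyloxy)benzoyloxy]daucan-4β-ol
Conditions: mCPBA (1.1 equiv), NaHCO3, CH2Cl2, 0 °C
Reagents that add atoms: 3-chloroperoxybenzoic acid, OOC(=O)c1cccc(Cl)c1
Why: In the Prilezhaev epoxidation of the only alkene, the peracid should approach the trans-hydroazulene from the α face, anti to the axial CH3-15, and set C8 and C9 together.

**Step 9**
Reactants: 19 8α,9α-epoxy-6α-[4-(acetyloxy)benzoyloxy]daucan-4β-ol
Product: 20 target
Conditions: K2CO3 (0.2 equiv), MeOH, 0 °C
Reagents that add atoms: none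
Why: Base-catalysed transesterification should cleave the activated phenolic acetate far faster than the hindered secondary aroate, and the oxirane and tertiary alcohol are inert to these conditions.

## Compound list

| No. | Name | SMILES | Role |
|---|---|---|---|
| 1 | 2,5-dimethylfuran | Cc1ccc(C)o1 | starting material |
| 2 | 1,1,3,3-tetrabromopropan-2-one | BrC(Br)C(=O)C(Br)Br | starting material |
| 3 | 2,4-dibromo-1,5-dimethyl-8-oxabicyclo[3.2.1]oct-6-en-3-one (C–Br epimers) | C[C@@]12C=C[C@@](C)(O1)C(Br)C(=O)C2Br | intermediate |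
| 4 | 1,5-dimethyl-8-oxabicyclo[3.2.1]oct-6-en-3-one | C[C@@]12C=C[C@@](C)(O1)CC(=O)C2 | intermediate |
| 5 | 1,5-dimethyl-8-oxabicyclo[3.2.1]octan-3-one | C[C@@]12CC[C@@](C)(O1)CC(=O)C2 | intermediate |
| 6 | 6-hydroxy-3,6-dimethylcyclohept-2-en-1-one (racemic) | CC1=CC(=O)CC(C)(O)CC1 | intermediate |
| 7 | 3,6-dimethylcyclohepta-2,6-dien-1-one | CC1=CC(=O)C=C(C)CC1 | intermediate |
| 8 | methyl 2-methylpropanoate | COC(=O)C(C)C | starting material |
| 9 | 1-(propan-2-yl)cyclopropan-1-ol | CC(C)C1(O)CC1 | intermediate |
| 10 | ethyl(4-methyl-3-oxopentyl)zinc | CC[Zn]CCC(=O)C(C)C | intermediate |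
| 11 | ethylzinc dienolate of the conjugate adduct | CC[Zn]OC1=C[C@](C)(CCC(=O)C(C)C)CCC(C)=C1 | intermediate |
| 12 | ethylzinc 4β-alkoxide of 4β-hydroxydauc-7-en-6-one | CC(C)[C@]1(O[Zn]CC)CC[C@]2(C)CCC(C)=CC(=O)[C@H]21 | intermediate |
| 13 | 4β-(trimethylsilyloxy)dauc-7-en-6-one | CC(C)[C@]1(O[Si](C)(C)C)CC[C@]2(C)CCC(C)=CC(=O)[C@H]21 | intermediate |
| 14 | 4-(acetyloxy)benzoyl chloride | CC(=O)Oc1ccc(cc1)C(Cl)=O | starting material |
| 15 | potassium 6,8-dienolate of 13 | CC(C)[C@]1(O[Si](C)(C)C)CC[C@]2(C)CC=C(C)C=C([O-])[C@H]21.[K+] | intermediate |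
| 16 | 6-[4-(acetyloxy)benzoyloxy]-4β-(trimethylsilyloxy)dauca-6,8-diene | CC(C)[C@]1(O[Si](C)(C)C)CC[C@]2(C)CC=C(C)C=C(OC(=O)c3ccc(OC(C)=O)cc3)[C@H]21 | intermediate |
| 17 | 6-[4-(acetyloxy)benzoyloxy]dauca-6,8-dien-4β-ol | CC(C)[C@]1(O)CC[C@]2(C)CC=C(C)C=C(OC(=O)c3ccc(OC(C)=O)cc3)[C@H]21 | intermediate |
| 18 | 6α-[4-(acetyloxy)benzoyloxy]dauc-8-en-4β-ol | CC(C)[C@]1(O)CC[C@]2(C)CC=C(C)C[C@H](OC(=O)c3ccc(OC(C)=O)cc3)[C@H]21 | intermediate |
| 19 | 8α,9α-epoxy-6α-[4-(acetyloxy)benzoyloxy]daucan-4β-ol | CC(C)[C@]1(O)CC[C@]2(C)C[C@@H]3O[C@]3(C)C[C@H](OC(=O)c3ccc(OC(C)=O)cc3)[C@H]21 | intermediate |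
| 20 | target | CC(C)[C@]1(O)CC[C@]2(C)C[C@@H]3O[C@]3(C)C[C@H](OC(=O)c3ccc(O)cc3)[C@H]21 | target |

Total step count: 9. Longest linear sequence: 8 (steps 1, 2, 3, 5, 6, 7, 8, 9).

## Steps most likely to fail

**1. Step 5.**
- What may go wrong:
  - The zinc cyclopropoxide may open slowly.
  - The homoenolate may be lost by protonation or β-hydride loss.
  - Discrimination between enone faces may be poor.
  - A second conjugate addition may occur.
- Fallback with known chemistry, from 7 back to 13:
  - Cu/chiral-NHC-catalysed conjugate addition of 4-methylpent-3-enylmagnesium bromide F1 (from commercial 5-bromo-2-methylpent-2-ene and Mg) to 7 would give 3,6-dimethyl-6-(4-methylpent-3-enyl)cyclohept-2-enone F2.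
  - mCPBA would epoxidise only the electron-rich side-chain alkene, giving the epoxide F3.
  - BF3·OEt2 (Meinwald rearrangement, hydride shift) would give the isopropyl diketone F4.
  - KOH/MeOH would equilibrate F4 by intramolecular aldol reaction to 4β-hydroxydauc-7-en-6-one F5.
  - TMSOTf/2,6-lutidine would then give 13.

**2. Step 7.**
- What may go wrong: hydrogen may add 1,4 across the diene, or the remote alkene may be over-reduced.
- Fallback, from 17 back to 19: the order of the two oxidation-state changes is reversed. Dimethyldioxirane in acetone at −20 °C would epoxidise the more electron-rich distal C8=C9 from the α face, giving the 8α,9α-epoxy enol aroate F6. With no diene left, the same directed hydrogenation of C6=C7 would lead directly to 19.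

**3. Step 6.**
- What may go wrong: deprotonation may occur at CH3-14 or at C5, or the dienolate may be acylated on carbon instead of oxygen.
- Fallback, from 13 back to 16: soft, equilibrating enolisation with TMSOTf/Et3N would give the thermodynamic endocyclic bis-silyl dienol ether F7. CsF together with 14 (acyl fluoride formed in the flask, fluoride-triggered O-acylation of the silyl dienol ether) would then give 16.

## Further compounds

F1 | step 5 | 4-methylpent-3-enylmagnesium bromide | CC(C)=CCC[Mg]Br
F2 | step 5 | 3,6-dimethyl-6-(4-methylpent-3-enyl)cyclohept-2-en-1-one | CC(C)=CCC[C@]1(C)CCC(C)=CC(=O)C1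
F3 | step 5 | 6-[2-(3,3-dimethyloxiran-2-yl)ethyl]-3,6-dimethylcyclohept-2-en-1-one (epimers at the oxirane CH) | CC1(C)OC1CC[C@]2(C)CCC(C)=CC(=O)C2
F4 | step 5 | 3,6-dimethyl-6-(4-methyl-3-oxopentyl)cyclohept-2-en-1-one | CC(C)C(=O)CC[C@]1(C)CCC(C)=CC(=O)C1
F5 | step 5 | 4β-hydroxydauc-7-en-6-one | CC(C)[C@]1(O)CC[C@]2(C)CCC(C)=CC(=O)[C@H]21
F6 | step 7 | 8α,9α-epoxy-6-[4-(acetyloxy)benzoyloxy]dauc-6-en-4β-ol | CC(C)[C@]1(O)CC[C@]2(C)C[C@@H]3O[C@]3(C)C=C(OC(=O)c3ccc(OC(C)=O)cc3)[C@H]21
F7 | step 6 | 4β,6-bis(trimethylsilyloxy)dauca-6,8-diene | CC(C)[C@]1(O[Si](C)(C)C)CC[C@]2(C)CC=C(C)C=C(O[Si](C)(C)C)[C@H]21
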